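**Retrosynthetic overview**
- The target is the unsymmetrical ortho–para dimer of (S)-curcuphenol. Cut the biaryl bond: both of its carbons are natural donor positions of phenols (the para carbon of ring A, the 4-hydroxyaryl ring, and the ortho carbon of ring B, the 2-hydroxyaryl ring).
- Ring A is used with reversed polarity as (S)-curcuquinone, a 4-hydroxyaryl cation (vinylogous enolonium) equivalent. Ring B enters as the through-conjugated dienolate of its dihydro form, a 3-methyl-6-alkylcyclohex-2-enone. Aldol condensation plus tautomerisation is redox neutral and loses only water.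
- Curcuquinone comes from the same enone by dehydrogenation to (S)-curcuphenol and aerobic para-oxidation.
- The enone comes from (S)-citronellal and methyl vinyl ketone by Robinson annulation, MeLi addition and oxidative 1,3-transposition. Both stereocentres are bought with citronellal.
- Ring order: one carbocycle is built once (step 1) and the material is split after step 3. Ring A is aromatised in step 4, and ring B last, in the coupling step.

Assumption: the SMILES fixes only the two sp3 centres (both S) and gives no axial descriptor, so the biaryl axis is left uncontrolled.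

**Step 1**
Reactants: 1 (S)-citronellal; 2 methyl vinyl ketone
Product: 4 4-[(2S)-6-methylhept-5-en-2-yl]cyclohex-2-en-1-one (both C-4 epimers), via keto aldehyde 3 (not isolated)
Conditions: Et2NSiMe3 (20 mol %), MeCN, reflux; then KOH (30 mol %), n-Bu4NOH (cat.), H2O/THF/Et2O, reflux
Reagents that add atoms: none
Why: Amine-catalysed Michael addition of the citronellal enamine to the enone, followed by intramolecular aldol condensation (Robinson annulation), is a known way from citronellal to this cyclohexenone; the side-chain centre is beta to the aldehyde and is untouched, and the new ring centre C-4 forms as a mixture that is erased later.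

**Step 2**
Reactants: 4 4-[(2S)-6-methylhept-5-en-2-yl]cyclohex-2-en-1-one
Product: 5 1-methyl-4-[(2S)-6-methylhept-5-en-2-yl]cyclohex-2-en-1-ol (diastereomer mixture)
Conditions: MeLi, Et2O, −78 °C; then H2O
Reagents that add atoms: methyllithium, [Li]C
Why: Hard methyllithium adds 1,2 to the enone carbonyl (1,2-addition); the new carbinol centre forms as a mixture, which does not matter because it becomes sp2 in step 3.

**Step 3**
Reactants: 5 1-methyl-4-[(2S)-6-methylhept-5-en-2-yl]cyclohex-2-en-1-ol
Product: 6 3-methyl-6-[(2S)-6-methylhept-5-en-2-yl]cyclohex-2-en-1-one (both C-6 epimers)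
Conditions: pyridinium chlorochromate, 4 Å MS, CH2Cl2, rt
Reagents that add atoms: pyridinium chlorochromate, [O-][Cr](=O)(=O)Cl.c1cc[nH+]cc1 (supplies the new carbonyl oxygen)
Why: In the Babler–Dauben oxidative 1,3-transposition the tertiary allylic chromate ester undergoes a [3,3] shift and is oxidised to the transposed enone, which places the oxygen next to the side-chain-bearing carbon and the methyl group para to it; no new stereocentre forms and the isolated trisubstituted alkene is inert.

**Step 4** (about half of 6)
Reactants: 6 3-methyl-6-[(2S)-6-methylhept-5-en-2-yl]cyclohex-2-en-1-one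
Product: 9 (S)-curcuphenol, via silyl dienol ether 7 (not isolated), via aryl silyl ether 8 (not isolated)
Conditions: LiN(iPr)2, THF, −78 °C; Me3SiCl; then DDQ (1.0 equiv), 2,6-lutidine, PhMe, 0 °C to rt; then K2CO3 (cat.), MeOH
Reagents that add atoms: none
Why: O-silylation under kinetic deprotonation gives a silyloxycyclohexadiene that DDQ aromatises by hydride abstraction and proton loss (silyl enol ether dehydrogenation), with any regioisomeric dienol ether converging on the same arene; ring centre C-6 is destroyed and the side-chain centre carries no acidic hydrogen.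

**Step 5**
Reactants: 9 (S)-curcuphenol
Product: 10 (S)-curcuquinone
Conditions: Co(salen) (5 mol %), O2 (1 atm), DMF, rt
Reagents that add atoms: dioxygen, O=O
Why: Cobalt–salen catalysed aerobic oxidation of a para-unsubstituted 2,5-dialkylphenol (the thymol-to-thymoquinone reaction type) oxygenates the only free para carbon through the phenoxyl radical and leaves the isolated alkene and the stereocentre alone.

**Step 6** (key step)
Reactants: 6 3-methyl-6-[(2S)-6-methylhept-5-en-2-yl]cyclohex-2-en-1-one; 10 (S)-curcuquinone
Product: 14 2',6-dimethyl-3,5'-bis[(2S)-6-methylhept-5-en-2-yl]biphenyl-2,4'-diol (target), via potassium dienolate 11 (not isolated), via quinol aldol adduct 12 (not isolated), via quinone methide 13 (not isolated)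
Conditions: 6, KN(SiMe3)2 (0.95 equiv), THF, 0 °C; CeCl3, −78 °C; 10; then AcOH, −78 to 40 °C
Reagents that add atoms: none
Why: Proposed new method: both carbons of the biaryl bond are donor positions of phenols, so ring A is used in polarity-reversed form as quinone 10 (a 4-hydroxyaryl cation, vinylogous enolonium, equivalent) and ring B as dienolate 11, equilibrated by a slight excess of ketone, whose alpha carbon C-2 is exactly the carbon that becomes the hindered ortho position; CeCl3 makes the dienolate more oxophilic and less reducing, so it adds 1,2 through a closed transition state to the less hindered carbonyl of 10 (next to the methyl-bearing carbon, not the sec-alkyl-bearing one) to give quinol 12, acid then triggers aldol dehydration to quinone methide 13, and two proton shifts aromatise both rings, so that the two hydrogens ring B gives up are those ring A needs and only water is lost; the closest known reaction types are the 1,2-addition of lithium and cerium enolates to p-benzoquinones (p-quinol synthesis), the alpha-selective aldol reaction of through-conjugated dienolates and the aldol condensation; all ring sp3 centres vanish, the two side-chain centres are not acidic and stay S, and the axis is not controlled.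

**Compound list**
1 | (S)-citronellal, (3S)-3,7-dimethyloct-6-enal | CC(C)=CCC[C@H](C)CC=O | starting material
2 | methyl vinyl ketone, but-3-en-2-one | CC(=O)C=C | starting material
3 | (3S)-3,7-dimethyl-2-(3-oxobutyl)oct-6-enal (C-2 epimers) | CC(C)=CCC[C@H](C)C(C=O)CCC(C)=O | intermediate
4 | 4-[(2S)-6-methylhept-5-en-2-yl]cyclohex-2-en-1-one (C-4 epimers) | CC(C)=CCC[C@H](C)C1C=CC(=O)CC1 | intermediate
5 | 1-methyl-4-[(2S)-6-methylhept-5-en-2-yl]cyclohex-2-en-1-ol (diastereomer mixture) | CC(C)=CCC[C@H](C)C1C=CC(C)(O)CC1 | intermediate
6 | 3-methyl-6-[(2S)-6-methylhept-5-en-2-yl]cyclohex-2-en-1-one (C-6 epimers) | CC(C)=CCC[C@H](C)C1CCC(C)=CC1=O | intermediate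
7 | trimethyl({5-methyl-2-[(2S)-6-methylhept-5-en-2-yl]cyclohexa-1,5-dien-1-yl}oxy)silane | CC(C)=CCC[C@H](C)C1=C(O[Si](C)(C)C)C=C(C)CC1 | intermediate
8 | trimethyl{5-methyl-2-[(2S)-6-methylhept-5-en-2-yl]phenoxy}silane | CC(C)=CCC[C@H](C)c1ccc(C)cc1O[Si](C)(C)C | intermediate
9 | (S)-curcuphenol, 5-methyl-2-[(2S)-6-methylhept-5-en-2-yl]phenol | CC(C)=CCC[C@H](C)c1ccc(C)cc1O | intermediate
10 | (S)-curcuquinone, 2-methyl-5-[(2S)-6-methylhept-5-en-2-yl]cyclohexa-2,5-diene-1,4-dione | CC(C)=CCC[C@H](C)C1=CC(=O)C(C)=CC1=O | intermediate
11 | potassium 3-methyl-6-[(2S)-6-methylhept-5-en-2-yl]cyclohexa-1,3-dien-1-olate | CC(C)=CCC[C@H](C)C1CC=C(C)C=C1[O-].[K+] | intermediate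
12 | 4-hydroxy-5-methyl-2-[(2S)-6-methylhept-5-en-2-yl]-4-{2-methyl-5-[(2S)-6-methylhept-5-en-2-yl]-6-oxocyclohex-2-en-1-yl}cyclohexa-2,5-dien-1-one | CC(C)=CCC[C@H](C)C1CC=C(C)C(C1=O)C1(O)C=C([C@@H](C)CCC=C(C)C)C(=O)C=C1C | intermediate
13 | p-quinone methide from loss of water from 12 (ring B C-2 doubly bonded to the former carbinol carbon of ring A) | CC(C)=CCC[C@H](C)C1CC=C(C)C(C1=O)=C1C=C([C@@H](C)CCC=C(C)C)C(=O)C=C1C | intermediate
14 | 2',6-dimethyl-3,5'-bis[(2S)-6-methylhept-5-en-2-yl]biphenyl-2,4'-diol | CC(C)=CCC[C@H](C)c1cc(-c2c(C)ccc([C@@H](C)CCC=C(C)C)c2O)c(C)cc1O | target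

**Totals**
- Total step count: 6.
- Longest linear sequence: 6 (1 → 4 → 5 → 6 → 9 → 10 → 14; the second portion of 6 enters in step 6).

**Steps most likely to fail**

**Step 6.** The risks are conjugate addition or electron transfer to the quinone instead of 1,2-addition, gamma attack of the dienolate, and retro-aldol before dehydration.

The fallback sets out from 9, uses 10 as before, and comes back at 14. NaH and ClC(O)NEt2 turn 9 into (S)-curcuphenyl N,N-diethylcarbamate F1. s-BuLi/TMEDA in THF at −78 °C removes the only free ortho hydrogen to give the ortho-lithiated carbamate F2, which adds 1,2 to the less hindered carbonyl of 10. On warming, the tertiary alkoxide takes over the carbamoyl group (O-to-O shift through a six-membered ring) and gives the quinol carbamate F3, in which the ring B phenol is already free. Zn in AcOH then expels the carbamate reductively and aromatises ring A to 14. This replaces the enolate by an aryl anion and the internal redox balance by an external reductant.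

**Step 5.** The risks are phenoxyl dimerisation and autoxidation of the side chain.

The fallback sets out from 9 and comes back at 10. NaNO2/HCl in EtOH at 0 °C nitrosates the free para position to 4-nitroso-(S)-curcuphenol F4. Na2S2O4 reduces this to 4-amino-(S)-curcuphenol F5. Aqueous FeCl3 oxidises and hydrolyses F5 to 10. The para oxygen is thus brought in through nitrogen by ionic chemistry instead of by a radical oxygenation.

**Step 4.** The risks are slow deprotonation at the hindered tertiary position, loss of the silyl group, and over-oxidation of the free phenol by DDQ.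

The fallback sets out from 6 and comes back at 9. LiN(iPr)2 followed by PhSeCl at −78 °C gives the 6-(phenylselanyl) enone F6. H2O2/pyridine in CH2Cl2 at 0 °C oxidises selenium, and syn elimination followed by tautomerisation of the cross-conjugated dienone gives 9. The hydride abstraction is replaced by a selenoxide elimination, and no quinone oxidant meets the phenol.

**Further compounds**
F1 | step 6 | (S)-curcuphenyl N,N-diethylcarbamate | CCN(CC)C(=O)Oc1cc(C)ccc1[C@@H](C)CCC=C(C)C
F2 | step 6 | ortho-lithiated carbamate | CCN(CC)C(=O)Oc1c([Li])c(C)ccc1[C@@H](C)CCC=C(C)C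
F3 | step 6 | quinol carbamate | CCN(CC)C(=O)OC1(C=C([C@@H](C)CCC=C(C)C)C(=O)C=C1C)c1c(C)ccc([C@@H](C)CCC=C(C)C)c1O
F4 | step 5 | 4-nitroso-(S)-curcuphenol | CC(C)=CCC[C@H](C)c1cc(N=O)c(C)cc1O
F5 | step 5 | 4-amino-(S)-curcuphenol | CC(C)=CCC[C@H](C)c1cc(N)c(C)cc1O
F6 | step 4 | 6-(phenylselanyl) enone | CC(C)=CCC[C@H](C)C1([Se]c2ccccc2)CCC(C)=CC1=O
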